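**Retrosynthetic overview**
- Candidone is traced back through its (2S)-flavan-4-ol to the 2,4-cis 4-methoxyflavan. These are oxidation-state changes at C4 only, so C2 is the one stereocentre that must last.
- Structural feature: in ring C, the atoms O1–C8a–C4a–C4 form the oxadiene of an ortho-quinone methide stabilised by the C5 and C7 methoxy groups of ring A. C2–C3 together with ring B is plain styrene.
- Key disconnection: C3–C4 and O1–C2 are formed by an enantioselective inverse-demand oxa-[4+2] reaction. The partners are 3-prenyl-4,6-dimethoxysalicylaldehyde, trimethyl orthoformate and styrene under a confined chiral Brønsted acid.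
- The C8–prenyl bond comes from an aromatic Claisen rearrangement of the 1,1-dimethylallyl ether. That ether is made from 2-hydroxy-4,6-dimethoxybenzaldehyde and the methyl carbonate of 2-methylbut-3-en-2-ol.
- Ring order: rings A and B are bought. Ring C is the only ring formed, in step 4.

Key step: step 4

Assumption: the sense of induction of the confined acid cannot be derived in advance, so the catalyst antipode that delivers 2S is the one used; both antipodes are made alike from (R)- or (S)-BINOL.

**Step 1**
Reactants: 1 2-methylbut-3-en-2-ol
Product: 2 methyl (2-methylbut-3-en-2-yl) carbonate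
Conditions: n-BuLi (1.05 equiv), THF, −78 °C; ClCO2Me, −78 °C → rt; distillation
Reagents that add atoms: methyl chloroformate, COC(=O)Cl
Why: Acylation of the lithium alkoxide of a tertiary allylic alcohol with a chloroformate (carbonate formation) is fast and irreversible at low temperature and leaves the allylic C–O bond untouched, so no allylic transposition can occur.

**Step 2**
Reactants: 3 2-hydroxy-4,6-dimethoxybenzaldehyde; 2 methyl (2-methylbut-3-en-2-yl) carbonate
Product: 4 2-[(2-methylbut-3-en-2-yl)oxy]-4,6-dimethoxybenzaldehyde (1,1-dimethylallyl ether)
Conditions: Pd(PPh3)4 (3 mol %), 2 (1.5 equiv), THF, 0–5 °C; Et3N-deactivated silica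
Reagents that add atoms: none
Why: In this decarboxylative Tsuji–Trost O-allylation, Pd(0) ionises 2 to the 1,1-dimethyl-π-allyl complex, the liberated methoxide deprotonates the acidic chelated phenol, and under kinetic control at low temperature the phenoxide bonds to the more substituted allyl terminus to give the tertiary ether.

**Step 3**
Reactants: 4 2-[(2-methylbut-3-en-2-yl)oxy]-4,6-dimethoxybenzaldehyde
Product: 6 2-hydroxy-4,6-dimethoxy-3-(3-methylbut-2-enyl)benzaldehyde, via ortho-dienone 5 (not isolated)
Conditions: N,N-diethylaniline, 140 °C, Ar
Reagents that add atoms: none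
Why: In this aromatic Claisen rearrangement the [3,3] shift, accelerated by the gem-dimethyl group, can only reach C3 because the other ortho position carries the formyl group, it inverts the allyl unit so that the O-bound 1,1-dimethylallyl group becomes a C-bound prenyl group, and dienone 5 re-aromatises by tautomerisation while the basic solvent suppresses acid-induced chroman formation.

**Step 4**
Reactants: 6 2-hydroxy-4,6-dimethoxy-3-(3-methylbut-2-enyl)benzaldehyde; 7 styrene; 8 trimethyl orthoformate
Product: 11 (2S,4S)-4,5,7-trimethoxy-8-(3-methylbut-2-enyl)-2-phenylchroman (2,4-cis), via dimethyl acetal 9 (not isolated), via oxocarbenium ion 10 (not isolated)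
Conditions: chiral imidodiphosphorimidate acid (IDPi, 3,3′-diaryl-BINOL backbone, N-Tf; 5 mol %), 7 (20 equiv), 8 (1.3 equiv, slow addition), 5 Å MS, toluene, −30 °C; Et3N quench at −30 °C
Reagents that add atoms: none
Why: Proposed new method: the acid turns 6 and 8 into acetal 9 and ionises it, pushed by the C5 and C7 methoxy groups, to ion 10, best seen as a 4-methoxy ortho-quinone methide that still carries the phenolic proton on O1 and sits in the pocket of the chiral anion; the CH2 terminus of 7 then bonds to C4 while O1 closes onto the charge building up at benzylic C2, and loss of the O1 proton returns the catalyst. The closest known reaction types are the racemic Lewis- or Brønsted-acid three-component chroman synthesis from salicylaldehydes, orthoformates and styrenes, and the confined-acid-catalysed enantioselective intramolecular [4+2] reaction of alkoxy ortho-quinone methides made from salicylaldehydes and unsaturated alcohols, so only the union of intermolecular styrene capture with anion control is new. Ring C is closed by the intermolecular, asynchronous inverse-demand oxa-[4+2] cycloaddition itself (O1–C8a–C4a–C4 plus C3–C2), whose late event is the six-membered capture of the C2 cation by O1. C2 is set by the chiral counter-anion, which leaves one prochiral face of styrene open to the ion-paired oxadiene, and C4 follows from C2 through the endo placement of the phenyl ring under the E-configured C4=O+Me unit, which gives the 2,4-cis (2S,4S) isomer. The step needs regio-, chemo- and face selectivity: the polarity of 10 (C4 electrophilic, O1 nucleophilic) against styrene (CH2 nucleophilic) fixes the 2-phenyl regiochemistry, the prenyl group of the same molecule sits at C8 across ring A and cannot reach C4, and the prenyl alkenes and the free C6–H position of other molecules are held back by the large excess of the small styrene and by the narrow catalyst pocket. The low temperature made possible by donor-assisted ionisation keeps the ortho-prenyl phenol from acid cyclisation to a 2,2-dimethylchroman, and a leak in the cis/trans sense costs nothing as long as both isomers share 2S, because C4 becomes trigonal in step 6.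

**Step 5**
Reactants: 11 (2S,4S)-4,5,7-trimethoxy-8-(3-methylbut-2-enyl)-2-phenylchroman
Product: 12 (2S)-5,7-dimethoxy-8-(3-methylbut-2-enyl)-2-phenylchroman-4-ol (both C4 epimers, used crude)
Conditions: HCl (10 mM), THF–H2O (3:1), 5 mM in 11, 0 °C → rt; NaHCO3 quench
Reagents that add atoms: water, O
Why: In this SN1 solvolysis of a benzylic ether the C4–OMe bond is ortho/para to three oxygen donors (O1, 5-OMe, 7-OMe) and ionises in very dilute acid, the large excess of water at high dilution should trap the cation faster than C6 of a second molecule can, and C2, the aryl methyl ethers and the prenyl alkene (no free phenol is left beside it) are untouched, so the configuration at C4 does not matter.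

**Step 6**
Reactants: 12 (2S)-5,7-dimethoxy-8-(3-methylbut-2-enyl)-2-phenylchroman-4-ol
Product: 13 candidone, (2S)-5,7-dimethoxy-8-(3-methylbut-2-enyl)-2-phenylchroman-4-one
Conditions: TPAP (5 mol %), NMO (1.5 equiv), 4 Å MS, CH2Cl2, 0 °C → rt; short neutral silica pad
Reagents that add atoms: none
Why: The Ley–Griffith oxidation of a secondary benzylic alcohol runs without acid, so both C4 epimers converge on the ketone, the acid-labile alcohol does not ionise, the trisubstituted alkene is inert, and C2, which could only be lost by acid- or base-induced retro-oxa-Michael opening to the chalcone, is kept.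

**Compound list**
1 | 2-methylbut-3-en-2-ol | C=CC(C)(C)O | starting material
2 | methyl (2-methylbut-3-en-2-yl) carbonate | C=CC(C)(C)OC(=O)OC | intermediate
3 | 2-hydroxy-4,6-dimethoxybenzaldehyde | COc1cc(O)c(C=O)c(OC)c1 | starting material
4 | 2-[(2-methylbut-3-en-2-yl)oxy]-4,6-dimethoxybenzaldehyde | COc1cc(OC(C)(C)C=C)c(C=O)c(OC)c1 | intermediate
5 | 2,4-dimethoxy-5-(3-methylbut-2-enyl)-6-oxocyclohexa-1,3-diene-1-carbaldehyde (racemic, transient ortho-dienone) | O=CC1=C(OC)C=C(OC)C(CC=C(C)C)C1=O | intermediate
6 | 2-hydroxy-4,6-dimethoxy-3-(3-methylbut-2-enyl)benzaldehyde | COc1cc(OC)c(C=O)c(O)c1CC=C(C)C | intermediate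
7 | styrene | C=Cc1ccccc1 | starting material
8 | trimethyl orthoformate | COC(OC)OC | starting material
9 | 2-(dimethoxymethyl)-3,5-dimethoxy-6-(3-methylbut-2-enyl)phenol | COc1cc(OC)c(C(OC)OC)c(O)c1CC=C(C)C | intermediate
10 | [2-hydroxy-4,6-dimethoxy-3-(3-methylbut-2-enyl)benzylidene](methyl)oxonium, ion pair with the chiral IDPi anion (cation drawn) | COc1cc(OC)c(C=[O+]C)c(O)c1CC=C(C)C | intermediate
11 | (2S,4S)-4,5,7-trimethoxy-8-(3-methylbut-2-enyl)-2-phenylchroman (2,4-cis 4-methoxyflavan) | COc1cc(OC)c2c(c1CC=C(C)C)O[C@H](c1ccccc1)C[C@@H]2OC | intermediate
12 | (2S)-5,7-dimethoxy-8-(3-methylbut-2-enyl)-2-phenylchroman-4-ol (C4 epimers) | COc1cc(OC)c2c(c1CC=C(C)C)O[C@H](c1ccccc1)CC2O | intermediate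
13 | candidone, (2S)-5,7-dimethoxy-8-(3-methylbut-2-enyl)-2-phenylchroman-4-one | COc1cc(OC)c2c(c1CC=C(C)C)O[C@H](c1ccccc1)CC2=O | target

**Total step count:** 6
**Longest linear sequence:** 6 (1 → 2 → 4 → 6 → 11 → 12 → 13)

**Steps most likely to fail**

1. **Step 4.**
   - What may go wrong: The triply donor-stabilised cation may react too slowly with styrene at a temperature that is safe for the prenyl group. Friedel–Crafts self-condensation at the free C6–H position could then take over. Other possible failures are capture by prenyl alkenes of other molecules, acid cyclisation of the prenyl phenol, re-ionisation at C4, cationic oligomerisation of styrene, and poor facial selectivity at C2.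
   - Fallback (known chemistry, from 6 to 13): Ring C is closed first and the C2–phenyl bond is made last.
     - Excess ethynylmagnesium bromide (THF, 0 °C, neutral quench) adds to 6 to give racemic 1-[2-hydroxy-4,6-dimethoxy-3-(3-methylbut-2-enyl)phenyl]prop-2-yn-1-ol F1.
     - F1 is oxidised crude with MnO2 (CH2Cl2) to 1-[2-hydroxy-4,6-dimethoxy-3-(3-methylbut-2-enyl)phenyl]prop-2-yn-1-one F2.
     - Diethylamine in ethanol promotes the 6-endo oxa-Michael closure to 5,7-dimethoxy-8-(3-methylbut-2-enyl)chromen-4-one F3.
     - A rhodium(I)/electron-poor atropisomeric bisphosphine catalysed asymmetric 1,4-addition of phenylboronic acid to F3 (toluene–H2O, 20 °C, ligand antipode chosen for 2S) then sets C2 and gives 13 directly.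

2. **Step 2.**
   - What may go wrong: The chelated, rather acidic phenol may be O-alkylated only slowly. Pd(0) may also re-ionise the tertiary ether, so that the allylation drifts from the branched to the linear mode, and the Claisen step would then deliver the wrong allyl isomer.
   - Fallback (from 3 to 4): A π-allyl intermediate is avoided altogether. Copper-catalysed propargylic etherification of 3 with 3-chloro-3-methylbut-1-yne (DBU, cat. CuCl2, MeCN, 0 °C) gives 2-[(2-methylbut-3-yn-2-yl)oxy]-4,6-dimethoxybenzaldehyde F4, for which no linear isomer is possible. Lindlar semihydrogenation (H2, Pd/CaCO3/Pb, quinoline, EtOAc) of the terminal alkyne then gives 4.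

3. **Step 5.**
   - What may go wrong: The C4 cation may lose the C3 proton (elimination of methanol to the flav-3-ene level). It may also be captured by the C6 position of a second flavan (oligomerisation) before water arrives.
   - Fallback (from 8 and 6 to 12, obtained as its single 4S epimer): The oxygen at C4 is freed without ever forming that cation.
     - 8 is transesterified with allyl alcohol (cat. TsOH, methanol distilled off) to triallyl orthoformate F5.
     - F5 replaces 8 in the cycloaddition of step 4 and should give (2S,4S)-4-(allyloxy)-5,7-dimethoxy-8-(3-methylbut-2-enyl)-2-phenylchroman F6.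
     - The unsubstituted allyl ether is then cleaved under non-acidic conditions with low-valent titanium (Ti(OiPr)4, n-BuMgCl, THF, rt). This reagent exchanges only onto the monosubstituted alkene and expels the C4 alkoxide.

**Further compounds**
F1 | step 4 | 1-[2-hydroxy-4,6-dimethoxy-3-(3-methylbut-2-enyl)phenyl]prop-2-yn-1-ol (racemic) | COc1cc(OC)c(C(O)C#C)c(O)c1CC=C(C)C
F2 | step 4 | 1-[2-hydroxy-4,6-dimethoxy-3-(3-methylbut-2-enyl)phenyl]prop-2-yn-1-one | COc1cc(OC)c(C(=O)C#C)c(O)c1CC=C(C)C
F3 | step 4 | 5,7-dimethoxy-8-(3-methylbut-2-enyl)chromen-4-one | COc1cc(OC)c2c(c1CC=C(C)C)OC=CC2=O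
F4 | step 2 | 2-[(2-methylbut-3-yn-2-yl)oxy]-4,6-dimethoxybenzaldehyde | COc1cc(OC(C)(C)C#C)c(C=O)c(OC)c1
F5 | step 5 | triallyl orthoformate | C=CCOC(OCC=C)OCC=C
F6 | step 5 | (2S,4S)-4-(allyloxy)-5,7-dimethoxy-8-(3-methylbut-2-enyl)-2-phenylchroman | COc1cc(OC)c2c(c1CC=C(C)C)O[C@H](c1ccccc1)C[C@@H]2OCC=C
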